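I started from the slowness of the autumn run against the noon run, which had 3.00 times its free catalyst on the same charge of starting material.

| flask | starting material | free catalyst | time |
|---|---|---|---|
| autumn | 0.300 M | 0.00900 M |  |
| summer | 0.120 M | 0.00900 M |  |
| dusk | 0.900 M | 0.00900 M |  |
| noon | 0.300 M | 0.0270 M |  |
| spring | 0.150 M | 0.00450 M | 45 min |

| run | time / min | [starting material] / M |
|---|---|---|
| autumn run | 7.5 | 0.209 |
| autumn run | 15 | 0.154 |
| autumn run | 22 | 0.119 |
| autumn run | 30 | 0.093 |
| autumn run | 38 | 0.076 |
| autumn run | 45 | 0.070 |
| summer run | 7.5 | 0.078 |
| summer run | 15 | 0.057 |
| summer run | 22 | 0.036 |
| summer run | 30 | 0.032 |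
| summer run | 38 | 0.009 |
| summer run | 45 | 0.013 |
| dusk run | 7.5 | 0.712 |
| dusk run | 15 | 0.561 |
| dusk run | 22 | 0.463 |
| dusk run | 30 | 0.380 |
| dusk run | 38 | 0.320 |
| dusk run | 45 | 0.292 |
| noon run | 7.5 | 0.133 |
| noon run | 15 | 0.080 |
| noon run | 22 | 0.046 |
| noon run | 30 | 0.029 |
| noon run | 38 | 0.032 |
| noon run | 45 | 0.025 |

(each reading ± 0.004 M)

- the power of [free catalyst] that the first rate follows, about the charge of the autumn run; measure it at two percent of starting material made into product
- the power of [starting material] that the first rate follows, about the charge of the autumn run; measure it at two percent of starting material made into product (one fixed amount of product, the same in the runs compared)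
- starting material in the spring run at 45 min, as a share of the starting material charged

- Overall: starting material -> product, with free catalyst as catalyst.
- Constant volume, constant temperature.
- The analysis sees a species whether free or bound.
- An order is taken over about fifteen percent of the charge, up and down.

Working with the fraction left, I compared the two runs at nearly equal free catalyst multiplied by time. The noon run kept 44.3% at 7.5 min, but the autumn run kept 39.7% at 22 min, less, so I suspected a loss that ran on the clock. I therefore split the logarithm of the fraction left into a part proportional to free catalyst and time and a part proportional to time. The two readings at 7.5 min then gave 0.0181 min⁻¹, give or take 0.00432 min⁻¹. I called this reading the leak, the first-order constant of a background reaction, the part of the logarithm gained per minute without free catalyst.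

But the spring run has half the free catalyst of the summer and autumn runs, so its 45 min carry about the free catalyst and time of their 22 min, and their charges bracket its charge. I kept each run's catalysed part at that reading and replaced its leak with the leak over 45 min. That left 19.8% from the summer run and 26.2% from the autumn run, and I committed to that span.

The forecast gave 30%, between 25% and 36%, above my span, with orders of 0.8 in free catalyst and 0.77 in starting material. Its stated ground was “Product must inhibit”.

The simulation gave 25.8% for the spring run, with orders of 0.96 in free catalyst and 0.60 in starting material.

    free catalyst + starting material ⇌ catalyst-substrate complex (6.780 M⁻¹ min⁻¹, 0.4956 min⁻¹)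
    catalyst-substrate complex → product + free catalyst (2.322 min⁻¹)
    free catalyst + product → spent catalyst + product (0.6360 M⁻¹ min⁻¹)
    starting material → decomposed substrate (0.01488 min⁻¹)

The path from starting material to decomposed substrate moved the readings by 28 in units of the scatter. In the dusk run, product reached a quarter of the charge at 22.0 min, when the reading left 51.4% as starting material, so 23.6% was in neither form, and the leak summed over that run's fractions left gave 28.9%.

The runs are simulated with constants of no real substance; scatter was added.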